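All runs come from a simulation on assumed constants.

Two numbers are asked of this flask, G and E at the end, and one quantity answers both.

in all of them: L 2 mol%; Z 1 mol%
- dusk: Q 0.13 M; J 1.2 equiv (fed, over 1.5 h); run made earlier; the fed solution adds 0.10 times the starting volume
- midnight: Q 0.20 M; J 1.2 equiv (fed, over 1.5 h); run made earlier; the fed solution adds 0.10 times the starting volume
- flask: Q 0.090 M; J 1.20 equiv (fed, over 1.5 h); the fed solution adds 0.10 times the starting volume; time 12 d

| run | time / d | G / % | E / % | Q / % |
|---|---|---|---|---|
| dusk | 1.67 | 63.8 | 35.6 | 0.1 |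
| dusk | 4.00 | 57.9 | 41.5 | 0 |
| dusk | 8.00 | 58.3 | 43.1 | 0.1 |
| dusk | 12.0 | 57.9 | 42.9 | 0 |
| midnight | 1.67 | 65.2 | 34.9 | 0 |
| midnight | 4.00 | 58.4 | 43.0 | 0.2 |
| midnight | 8.00 | 57.4 | 42.8 | 0.5 |
| midnight | 12.0 | 57.7 | 43.2 | 0.1 |

(scatter of a reading: 0.5 percentage points)

- amounts are per litre of the starting volume; all of the dose is in the solution fed
- what was read earlier has a scatter of 0.5 percentage points, one standard deviation

* G at 12 d, in percent of the Q charged
* E at 12 d, in percent of the Q charged

Draw the curve of G from the two earlier runs. Its rise lies before the first reading: at 1.67 d the dusk run holds 0.1% of Q and the midnight run 0%. There G reads 63.8% and 65.2%, then it bends down, and by 4.00 d it reads 57.9% and 58.4%, the level it keeps up to 12.0 d. So start with that level, and call the plateau share 57.3%: the part of G in G plus E at the last readings of both runs, a split that looks like thermodynamic control.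

Now join the knee to it. If you suppose that G is made first and its excess over the plateau decays steadily, the excess at the first reading gives a half-life of about 0.650 d. That is far shorter than the 12 d of this flask, so you can expect the flask, at 0.090 M, to stand on its plateau. Your reckoning gives G at 57.3% and E at 42.7%.

The forecast gives 57.7% of G and 42.6% of E, holding of the plateau that “it does not depend on concentration”; its G lies 0.40 percentage points above your reckoning.

The flask gives 57.1% of G and 42.9% of E.

    Q + L → L + D (k = 5.20 M⁻¹ min⁻¹)
    J + Z + D → Z + G (k = 160 M⁻² min⁻¹)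
    G ⇌ E (K = 0.750, k = 3.50 × 10⁻⁴ min⁻¹)

Now take the neighbour flask with 0.720 equiv of J, which ends with 0% of its J, so J is the limiting reagent there. If each J makes one G or E, the share puts G at 41.3% and E at 30.7%. That neighbour gives 41.1% of G and 30.9% of E, with 28.0% of the Q standing as D.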